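**Plan**

1. Retrosynthesis: both C–Br bonds are cut last, each CHBr going back to a ketone by way of a vinyl bromide. Ring A is cut at the CH2–C1′ bond and taken back to p-benzoquinone monoketal. The CH2–C1 bond is cut to a C1 ketone. In the core, the C7a–C7 bond and the lactone C–O bond are cut together, leaving a 3,3-disubstituted cyclopentanone.
2. Forward order: cyclopentanone with the quaternary carbon (conjugate addition of a 5-methyl-2-furyl group, a masked 1,4-diketone), then the six-membered carbocycle and the bridged γ-lactone in one aldol–lactonisation cascade, then one-carbon homologation at C1, then ring A grown from a p-quinol, then both bromines in the last two steps.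
3. Enabling feature: C7, the tertiary carbon that carries the lactone oxygen, is β to C1 and 1,3 to the carboxyl carbon on the angular C3a. With C1 as a ketone, the C7a–C7 bond is an aldol bond, and the C3a ester, 1,3-diaxial to the new hydroxyl, traps it as the 6-oxabicyclo[3.2.1]octan-7-one.
4. Stereochemistry: C3a by asymmetric catalysis; C7 and C7a relayed from it in the cascade; C1 by equilibration of an aldehyde; C1′ by catalytic desymmetrisation of the p-quinol; C4 and C4′ by substrate-controlled hydrogen-atom-transfer hydrogenation of vinyl bromides.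

Key step: step 3

Remark: the two starting materials of step 1 and the quinone monoketal of step 7 are taken as commercial, and the sense of induction of each chiral catalyst is assumed to be set by the choice of ligand antipode. Core locants follow octahydro-1H-indene (C1 bears the CH2 link, C3a the lactone carbonyl, C7 the methyl group and the lactone oxygen); ring A is C1′ (carbinol), C3′ (gem-dimethyl), C4′ (bromine).

**Route**

Step 1
Reactants: 1 methyl 3-oxocyclopent-1-ene-1-carboxylate; 2 2-methylfuran
Product: 5 methyl (1R)-1-(5-methylfuran-2-yl)-3-oxocyclopentane-1-carboxylate, via 5-methyl-2-furyllithium 3 (not isolated), via dimethyl(5-methyl-2-furyl)aluminium 4 (not isolated)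
Conditions: 2, n-BuLi, THF, −78 → 0 °C; Me2AlCl, −78 °C; then 1, Cu(OTf)2 (5 mol %), chiral sulfonate-bearing imidazolinium salt (N-heterocyclic carbene precursor, 5 mol %), THF, −30 °C; aq. work-up
Reagents that add atoms: none
Why: Copper-catalysed enantioselective conjugate addition of a heteroaryl–aluminium reagent to a β-substituted cyclic enone should place the furyl group on the ester-bearing β-carbon, the chiral carbene–copper complex choosing the enone face and so setting the quaternary centre (later C3a).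

Step 2
Reactants: 5 methyl (1R)-1-(5-methylfuran-2-yl)-3-oxocyclopentane-1-carboxylate
Product: 7 methyl (1R)-3-oxo-1-(4-oxopentanoyl)cyclopentane-1-carboxylate, via cis-enedione 6 (not isolated)
Conditions: NBS, NaHCO3, acetone/H2O, −20 °C; then Zn, AcOH, 23 °C
Reagents that add atoms: water, O
Why: Oxidative ring opening of the 2,5-disubstituted furan to the cis-enedione followed by zinc reduction of its C=C bond should unmask the 1,4-diketone under conditions that leave the quaternary stereocentre untouched.

Step 3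
Reactants: 7 methyl (1R)-3-oxo-1-(4-oxopentanoyl)cyclopentane-1-carboxylate
Product: 10 (3aR,7R,7aS)-7-methyl-1,4-dioxooctahydro-1H-indene-3a,7-carbolactone, via pyrrolidine enamine 8 (not isolated), via trans-fused ketol 9 (not isolated)
Conditions: pyrrolidine (0.3 equiv), AcOH (0.3 equiv), toluene, 23 → 45 °C
Reagents that add atoms: none
Why: Pyrrolidinium acetate should convert the cyclopentanone of 7, the ketone most prone to enamine formation, into enamine 8, whose ring carbon between the ketone and the quaternary carbon adds to the side-chain methyl ketone; the closest known reactions are amine-catalysed intramolecular ketone aldol cyclisations of triketones (Hajos–Parrish type) and aldol–lactonisation cascades. The carbocycle closes by this 6-(enolexo)-exo-trig aldol addition, and the lactone closes by 5-exo-trig acyl substitution of the tertiary hydroxyl on the 1,3-diaxial methyl ester with loss of methanol, giving the 6-oxabicyclo[3.2.1]octan-7-one. C7 is controlled by the C3a stereocentre, because only the ketol whose hydroxyl is cis to the ester on the new ring can lactonise, while its C7 epimer returns to 7 by retro-aldol reaction. C7a is set under thermodynamic control, since it is α to the C1 ketone and only the trans-fused hydrindanone ketol 9 leads to a cis-fused lactone/cyclopentanone pair, whereas the C7a epimer would need a trans-fused bicyclo[3.3.0] unit. The step needs chemoselectivity for this enamine over enolisation of the methyl ketone (whose attack on the ketone next to the quaternary carbon would end in a cyclopentenone) and must avoid dehydration of the ketol and β-elimination of the lactone carboxylate from the product. Fast enamine formation at the cyclopentanone, reversibility of every aldol addition, and the fact that irreversible lactonisation is open only to 9, together with mild, weakly acidic conditions, should secure this.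

Step 4
Reactants: 10 (3aR,7R,7aS)-7-methyl-1,4-dioxooctahydro-1H-indene-3a,7-carbolactone
Product: 12 (1R,3aR,7R,7aS)-1-formyl-7-methyl-4-oxooctahydro-1H-indene-3a,7-carbolactone, via enol ether 11 (not isolated)
Conditions: Ph3P(CH2OMe)Cl, KHMDS, THF, −78 → 0 °C; then 2 M HCl, THF, 23 °C
Reagents that add atoms: (methoxymethyl)triphenylphosphonium chloride, COC[P+](c1ccccc1)(c1ccccc1)c1ccccc1.[Cl-]; water, O
Why: Wittig methoxymethylenation should select the cyclopentanone over the C4 ketone flanked by the quaternary C3a, and acid hydrolysis of the enol ether gives the aldehyde, whose α-carbon C1 should equilibrate to the epimer with the formyl group trans to C7 on the convex face (thermodynamic control).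

Step 5
Reactants: 12 (1R,3aR,7R,7aS)-1-formyl-7-methyl-4-oxooctahydro-1H-indene-3a,7-carbolactone
Product: 13 (1R,3aR,4S,7R,7aS)-4-hydroxy-1-(hydroxymethyl)-7-methyloctahydro-1H-indene-3a,7-carbolactone
Conditions: NaBH4, MeOH, 0 °C
Reagents that add atoms: none
Why: Borohydride reduction of the aldehyde and of the C4 ketone masks C4 against the organolithium and enolate steps ahead; hydride should approach C4 anti to the axial lactone carbonyl to give the equatorial alcohol, whose configuration is immaterial because C4 is re-oxidised in step 11.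

Step 6
Reactants: 13 (1R,3aR,4S,7R,7aS)-4-hydroxy-1-(hydroxymethyl)-7-methyloctahydro-1H-indene-3a,7-carbolactone
Product: 15 (1R,3aR,4S,7R,7aS)-1-(iodomethyl)-7-methyl-4-(triethylsilyloxy)octahydro-1H-indene-3a,7-carbolactone, via iodo alcohol 14 (not isolated)
Conditions: I2, PPh3, imidazole, CH2Cl2, 0 °C; then Et3SiCl, 23 °C
Reagents that add atoms: iodine, II; chlorotriethylsilane, CC[Si](Cl)(CC)CC
Why: Appel-type iodination should discriminate the primary from the neopentylic secondary alcohol, which is then silylated in the same flask so that no alkoxide can later displace the cis-disposed iodide.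

Step 7
Reactants: 15 (1R,3aR,4S,7R,7aS)-1-(iodomethyl)-7-methyl-4-(triethylsilyloxy)octahydro-1H-indene-3a,7-carbolactone; 16 4,4-dimethoxycyclohexa-2,5-dien-1-one
Product: 19 (1S,3aR,4S,7R,7aS)-4-hydroxy-1-[(1-hydroxy-4-oxocyclohexa-2,5-dien-1-yl)methyl]-7-methyloctahydro-1H-indene-3a,7-carbolactone, via alkyllithium 17 (not isolated), via dimethyl ketal 18 (not isolated)
Conditions: t-BuLi (2.1 equiv), Et2O/pentane, −78 °C; 16, −78 °C; then 1 M HCl, THF, 23 °C
Reagents that add atoms: water, O
Why: Iodine–lithium exchange should outrun attack on the hindered lactone (which the CH2Li group cannot reach within the molecule, being trans to the lactone carbonyl on the cyclopentane), and 1,2-addition to the quinone monoketal followed by acid hydrolysis of ketal and silyl ether gives the p-quinol, whose carbinol carbon carries two identical enone arms and is therefore not yet a stereocentre.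

Step 8
Reactants: 19 (1S,3aR,4S,7R,7aS)-4-hydroxy-1-[(1-hydroxy-4-oxocyclohexa-2,5-dien-1-yl)methyl]-7-methyloctahydro-1H-indene-3a,7-carbolactone
Product: 20 (1S,3aR,4S,7R,7aS)-4-hydroxy-1-{[(1R)-1-hydroxy-4-oxocyclohex-2-en-1-yl]methyl}-7-methyloctahydro-1H-indene-3a,7-carbolactone
Conditions: Cu(OAc)2 (5 mol %), DTBM-SEGPHOS (one antipode, 5.5 mol %), (EtO)2MeSiH, t-BuOH, toluene, 0 °C
Reagents that add atoms: none
Why: Copper hydride-catalysed asymmetric conjugate reduction should desymmetrise the cyclohexadienone by reducing one of its two diastereotopic enone arms (the 2-silyloxydiene formed cannot be reduced again), which makes C1′ a stereocentre under catalyst control.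

Step 9
Reactants: 20 (1S,3aR,4S,7R,7aS)-4-hydroxy-1-{[(1R)-1-hydroxy-4-oxocyclohex-2-en-1-yl]methyl}-7-methyloctahydro-1H-indene-3a,7-carbolactone
Product: 22 (1S,3aR,4S,7R,7aS)-4-hydroxy-1-{[(1S)-1-hydroxy-5,5-dimethyl-4-oxocyclohex-2-en-1-yl]methyl}-7-methyloctahydro-1H-indene-3a,7-carbolactone, via monomethyl enone 21 (not isolated)
Conditions: LDA (3.3 equiv), THF, −78 °C, MeI (1.1 equiv); then LDA (1.5 equiv), MeI (1.5 equiv), −78 → −20 °C
Reagents that add atoms: iodomethane, CI
Why: The enone can enolise only at its α′-CH2 (the γ-carbon is quaternary), so two kinetic enolate methylations should place both methyl groups on the carbon next to the ketone on the reduced arm, while the lithium alkoxides of the two hindered alcohols are not alkylated at low temperature; no stereocentre is formed.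

Step 10
Reactants: 22 (1S,3aR,4S,7R,7aS)-4-hydroxy-1-{[(1S)-1-hydroxy-5,5-dimethyl-4-oxocyclohex-2-en-1-yl]methyl}-7-methyloctahydro-1H-indene-3a,7-carbolactone
Product: 23 (1S,3aR,4S,7R,7aS)-4-hydroxy-1-{[(1S)-1-hydroxy-3,3-dimethyl-4-oxocyclohexyl]methyl}-7-methyloctahydro-1H-indene-3a,7-carbolactone
Conditions: H2 (1 atm), Pd/C, EtOAc, 23 °C
Reagents that add atoms: none
Why: Catalytic hydrogenation of the enone C=C bond should proceed without touching ketone, lactone or alcohols, and creates no stereocentre.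

Step 11
Reactants: 23 (1S,3aR,4S,7R,7aS)-4-hydroxy-1-{[(1S)-1-hydroxy-3,3-dimethyl-4-oxocyclohexyl]methyl}-7-methyloctahydro-1H-indene-3a,7-carbolactone
Product: 24 (1S,3aR,7R,7aS)-1-{[(1S)-1-hydroxy-3,3-dimethyl-4-oxocyclohexyl]methyl}-7-methyl-4-oxooctahydro-1H-indene-3a,7-carbolactone
Conditions: Dess–Martin periodinane, CH2Cl2, 23 °C
Reagents that add atoms: none
Why: Dess–Martin oxidation of the secondary alcohol should return the C4 ketone, the tertiary C1′ alcohol being inert to oxidation.

Step 12
Reactants: 24 (1S,3aR,7R,7aS)-1-{[(1S)-1-hydroxy-3,3-dimethyl-4-oxocyclohexyl]methyl}-7-methyl-4-oxooctahydro-1H-indene-3a,7-carbolactone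
Product: 26 (1S,3aS,7R,7aS)-4-bromo-1-{[(1R)-4-bromo-5,5-dimethyl-1-(trimethylsilyloxy)cyclohex-3-en-1-yl]methyl}-7-methyl-2,3,3a,6,7,7a-hexahydro-1H-indene-3a,7-carbolactone, via trimethylsilyl ether 25 (not isolated)
Conditions: N-(trimethylsilyl)imidazole, CH2Cl2, 23 °C; then (PhO)3P, Br2, Et3N, CH2Cl2, −60 → 40 °C
Reagents that add atoms: N-(trimethylsilyl)imidazole, C[Si](C)(C)n1ccnc1; bromine, BrBr
Why: Each ketone has α-hydrogens on one side only (the other α-carbon is quaternary), so the triphenyl phosphite–bromine reagent (ketone to vinyl halide conversion) should turn both into single vinyl bromides, the tertiary alcohol having been masked as its silyl ether beforehand.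

Step 13
Reactants: 26 (1S,3aS,7R,7aS)-4-bromo-1-{[(1R)-4-bromo-5,5-dimethyl-1-(trimethylsilyloxy)cyclohex-3-en-1-yl]methyl}-7-methyl-2,3,3a,6,7,7a-hexahydro-1H-indene-3a,7-carbolactone
Product: 28 (1S,3aS,4S,7R,7aS)-4-bromo-1-{[(1S,4S)-4-bromo-1-hydroxy-3,3-dimethylcyclohexyl]methyl}-7-methyloctahydro-1H-indene-3a,7-carbolactone, via silyl ether 27 (not isolated)
Conditions: Mn(dpm)3 (20 mol %), PhSiH3, t-BuOOH, i-PrOH, 23 °C; then 1 M HCl, THF, 0 °C
Reagents that add atoms: none
Why: Hydrogen-atom-transfer hydrogenation of the two vinyl bromides (metal hydride H-atom transfer to the CH terminus, then H-atom capture by the α-bromo radical) keeps both C–Br bonds; the second hydrogen should arrive at C4 anti to the axial lactone bridge and at C4′ axially, anti to the axial C3′ methyl in the chair with the CH2 substituent equatorial, so both bromines end equatorial (4S, 4′S), and acid then removes the silyl group.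

**Compound list**

1 | methyl 3-oxocyclopent-1-ene-1-carboxylate | COC(=O)C1=CC(=O)CC1 | starting material
2 | 2-methylfuran | Cc1ccco1 | starting material
3 | 5-methyl-2-furyllithium | [Li]c1ccc(C)o1 | intermediate
4 | dimethyl(5-methyl-2-furyl)aluminium | C[Al](C)c1ccc(C)o1 | intermediate
5 | methyl (1R)-1-(5-methylfuran-2-yl)-3-oxocyclopentane-1-carboxylate | COC(=O)[C@@]1(CCC(=O)C1)c1ccc(C)o1 | intermediate
6 | methyl (1R)-3-oxo-1-[(2Z)-4-oxopent-2-enoyl]cyclopentane-1-carboxylate | COC(=O)[C@@]1(CCC(=O)C1)C(=O)/C=C\C(C)=O | intermediate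
7 | methyl (1R)-3-oxo-1-(4-oxopentanoyl)cyclopentane-1-carboxylate | COC(=O)[C@@]1(CCC(=O)C1)C(=O)CCC(C)=O | intermediate
8 | methyl (1R)-1-(4-oxopentanoyl)-3-(pyrrolidin-1-yl)cyclopent-2-ene-1-carboxylate | COC(=O)[C@@]1(CCC(N2CCCC2)=C1)C(=O)CCC(C)=O | intermediate
9 | methyl (3aR,7R,7aS)-7-hydroxy-7-methyl-1,4-dioxooctahydro-1H-indene-3a-carboxylate | O=C1CC[C@]2(C(=O)OC)C(=O)CC[C@@](C)(O)[C@@H]12 | intermediate
10 | (3aR,7R,7aS)-7-methyl-1,4-dioxooctahydro-1H-indene-3a,7-carbolactone | O=C1CC[C@]23C(=O)O[C@](C)(CCC2=O)[C@@H]13 | intermediate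
11 | (3aR,7R,7aS)-1-(methoxymethylidene)-7-methyl-4-oxooctahydro-1H-indene-3a,7-carbolactone (E/Z mixture) | COC=C1CC[C@]23C(=O)O[C@](C)(CCC2=O)[C@@H]13 | intermediate
12 | (1R,3aR,7R,7aS)-1-formyl-7-methyl-4-oxooctahydro-1H-indene-3a,7-carbolactone | O=C[C@@H]1CC[C@]23C(=O)O[C@](C)(CCC2=O)[C@@H]13 | intermediate
13 | (1R,3aR,4S,7R,7aS)-4-hydroxy-1-(hydroxymethyl)-7-methyloctahydro-1H-indene-3a,7-carbolactone | OC[C@@H]1CC[C@]23C(=O)O[C@](C)(CC[C@@H]2O)[C@@H]13 | intermediate
14 | (1R,3aR,4S,7R,7aS)-4-hydroxy-1-(iodomethyl)-7-methyloctahydro-1H-indene-3a,7-carbolactone | IC[C@@H]1CC[C@]23C(=O)O[C@](C)(CC[C@@H]2O)[C@@H]13 | intermediate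
15 | (1R,3aR,4S,7R,7aS)-1-(iodomethyl)-7-methyl-4-(triethylsilyloxy)octahydro-1H-indene-3a,7-carbolactone | IC[C@@H]1CC[C@]23C(=O)O[C@](C)(CC[C@@H]2O[Si](CC)(CC)CC)[C@@H]13 | intermediate
16 | 4,4-dimethoxycyclohexa-2,5-dien-1-one | COC1(OC)C=CC(=O)C=C1 | starting material
17 | alkyllithium from 15 (CH2Li in place of CH2I) | [Li]C[C@@H]1CC[C@]23C(=O)O[C@](C)(CC[C@@H]2O[Si](CC)(CC)CC)[C@@H]13 | intermediate
18 | (1S,3aR,4S,7R,7aS)-1-[(1-hydroxy-4,4-dimethoxycyclohexa-2,5-dien-1-yl)methyl]-7-methyl-4-(triethylsilyloxy)octahydro-1H-indene-3a,7-carbolactone | COC1(OC)C=CC(O)(C[C@@H]2CC[C@]34C(=O)O[C@](C)(CC[C@@H]3O[Si](CC)(CC)CC)[C@@H]24)C=C1 | intermediate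
19 | (1S,3aR,4S,7R,7aS)-4-hydroxy-1-[(1-hydroxy-4-oxocyclohexa-2,5-dien-1-yl)methyl]-7-methyloctahydro-1H-indene-3a,7-carbolactone | O=C1C=CC(O)(C[C@@H]2CC[C@]34C(=O)O[C@](C)(CC[C@@H]3O)[C@@H]24)C=C1 | intermediate
20 | (1S,3aR,4S,7R,7aS)-4-hydroxy-1-{[(1R)-1-hydroxy-4-oxocyclohex-2-en-1-yl]methyl}-7-methyloctahydro-1H-indene-3a,7-carbolactone | O=C1CC[C@@](O)(C[C@@H]2CC[C@]34C(=O)O[C@](C)(CC[C@@H]3O)[C@@H]24)C=C1 | intermediate
21 | 5-methyl-4-oxocyclohex-2-enyl analogue of 20 (mixture of epimers at the methyl-bearing carbon) | CC1C[C@@](O)(C[C@@H]2CC[C@]34C(=O)O[C@](C)(CC[C@@H]3O)[C@@H]24)C=CC1=O | intermediate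
22 | (1S,3aR,4S,7R,7aS)-4-hydroxy-1-{[(1S)-1-hydroxy-5,5-dimethyl-4-oxocyclohex-2-en-1-yl]methyl}-7-methyloctahydro-1H-indene-3a,7-carbolactone | CC1(C)C[C@@](O)(C[C@@H]2CC[C@]34C(=O)O[C@](C)(CC[C@@H]3O)[C@@H]24)C=CC1=O | intermediate
23 | (1S,3aR,4S,7R,7aS)-4-hydroxy-1-{[(1S)-1-hydroxy-3,3-dimethyl-4-oxocyclohexyl]methyl}-7-methyloctahydro-1H-indene-3a,7-carbolactone | CC1(C)C[C@@](O)(C[C@@H]2CC[C@]34C(=O)O[C@](C)(CC[C@@H]3O)[C@@H]24)CCC1=O | intermediate
24 | (1S,3aR,7R,7aS)-1-{[(1S)-1-hydroxy-3,3-dimethyl-4-oxocyclohexyl]methyl}-7-methyl-4-oxooctahydro-1H-indene-3a,7-carbolactone | CC1(C)C[C@@](O)(C[C@@H]2CC[C@]34C(=O)O[C@](C)(CCC3=O)[C@@H]24)CCC1=O | intermediate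
25 | 1′-O-trimethylsilyl ether of 24 | CC1(C)C[C@@](O[Si](C)(C)C)(C[C@@H]2CC[C@]34C(=O)O[C@](C)(CCC3=O)[C@@H]24)CCC1=O | intermediate
26 | (1S,3aS,7R,7aS)-4-bromo-1-{[(1R)-4-bromo-5,5-dimethyl-1-(trimethylsilyloxy)cyclohex-3-en-1-yl]methyl}-7-methyl-2,3,3a,6,7,7a-hexahydro-1H-indene-3a,7-carbolactone | CC1(C)C[C@@](O[Si](C)(C)C)(C[C@@H]2CC[C@]34C(=O)O[C@](C)(CC=C3Br)[C@@H]24)CC=C1Br | intermediate
27 | (1S,3aS,4S,7R,7aS)-4-bromo-1-{[(1S,4S)-4-bromo-3,3-dimethyl-1-(trimethylsilyloxy)cyclohexyl]methyl}-7-methyloctahydro-1H-indene-3a,7-carbolactone | CC1(C)C[C@@](O[Si](C)(C)C)(C[C@@H]2CC[C@]34C(=O)O[C@](C)(CC[C@@H]3Br)[C@@H]24)CC[C@@H]1Br | intermediate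
28 | (1S,3aS,4S,7R,7aS)-4-bromo-1-{[(1S,4S)-4-bromo-1-hydroxy-3,3-dimethylcyclohexyl]methyl}-7-methyloctahydro-1H-indene-3a,7-carbolactone | CC1(C)C[C@@](O)(C[C@@H]2CC[C@]34C(=O)O[C@](C)(CC[C@@H]3Br)[C@@H]24)CC[C@@H]1Br | target

**Step count and risks**

Total step count: 13. Longest linear sequence: 13 steps (1 → 28).

Steps most likely to fail:

Step 3. Dehydration of the ketol to the conjugated enone, or β-elimination of the lactone carboxylate from the product, may outrun epimerisation at C7a and lactonisation. Fallback, from 7 to 10: the aldol condensation is driven to completion on purpose (pyrrolidine, AcOH, then TsOH, toluene, reflux) to give the hydrindenone ester F1. Me3SiI (MeCN, 0 °C, aqueous work-up) then adds iodide to C7 of the enone, the neighbouring ester carbonyl displaces the tertiary iodide and loses its methyl group, and the liberated C1 ketone lets C7a equilibrate, which gives 10.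

Step 8. Discrimination between the two enone arms may be poor, so that C1′ forms with low selectivity, or reduction may go on to the saturated ketone. Fallback, from 19 to 23: both enone double bonds are hydrogenated (H2, Pd/C) to the symmetric hydroxy ketone F2. Diastereoselective deprotonation with a chiral lithium amide (lithium bis[(1R)-1-phenylethyl]amide or its antipode, excess, LiCl, THF, −100 °C) and trapping with MeI gives the 3′-methyl ketone F3 with C1′ now stereogenic. Thermodynamic methylation at the substituted α-carbon (KOt-Bu, t-BuOH, MeI) then gives 23.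

Step 7. Attack of tert-butyllithium or of the alkyllithium on the lactone, or protonation of the alkyllithium before it meets the quinone monoketal, may consume the iodide. Fallback, from 15 to 19: zinc insertion (Zn, LiCl, THF) gives the lactone-tolerant alkylzinc iodide F4. Negishi coupling with 4-bromophenyl tert-butyldimethylsilyl ether (Pd(OAc)2, SPhos, THF) gives the arene F5. Bu4NF removes both silyl groups to give the phenol F6, and oxidative dearomatisation of this para-alkylphenol (PhI(OAc)2, MeCN/H2O, 0 °C) gives 19.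

Further compounds
F1 | step 3 | methyl (3aR)-7-methyl-1,4-dioxo-1,2,3,4,5,6-hexahydro-3aH-indene-3a-carboxylate | O=C1CC[C@]2(C(=O)OC)C(=O)CCC(C)=C12
F2 | step 8 | (1S,3aR,4S,7R,7aS)-4-hydroxy-1-[(1-hydroxy-4-oxocyclohexyl)methyl]-7-methyloctahydro-1H-indene-3a,7-carbolactone | O=C1CCC(O)(C[C@@H]2CC[C@]34C(=O)O[C@](C)(CC[C@@H]3O)[C@@H]24)CC1
F3 | step 8 | 3′-methyl ketone, the monomethyl analogue of 23 (mixture of epimers at the methyl-bearing carbon) | CC1C[C@@](O)(C[C@@H]2CC[C@]34C(=O)O[C@](C)(CC[C@@H]3O)[C@@H]24)CCC1=O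
F4 | step 7 | alkylzinc iodide from 15 (CH2ZnI in place of CH2I) | I[Zn]C[C@@H]1CC[C@]23C(=O)O[C@](C)(CC[C@@H]2O[Si](CC)(CC)CC)[C@@H]13
F5 | step 7 | (1S,3aR,4S,7R,7aS)-1-[4-(tert-butyldimethylsilyloxy)benzyl]-7-methyl-4-(triethylsilyloxy)octahydro-1H-indene-3a,7-carbolactone | CC(C)(C)[Si](C)(C)Oc1ccc(C[C@@H]2CC[C@]34C(=O)O[C@](C)(CC[C@@H]3O[Si](CC)(CC)CC)[C@@H]24)cc1
F6 | step 7 | (1S,3aR,4S,7R,7aS)-4-hydroxy-1-(4-hydroxybenzyl)-7-methyloctahydro-1H-indene-3a,7-carbolactone | Oc1ccc(C[C@@H]2CC[C@]34C(=O)O[C@](C)(CC[C@@H]3O)[C@@H]24)cc1
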